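## Structural features

The target is a flavonol: a 4H-chromen-4-one in which benzo ring A is fused through C4a–C8a to the γ-pyranone ring C, with the 4-methoxyphenyl ring B attached to C2 by a single C–C bond. It has no stereocentre, so the whole difficulty lies in substitution pattern and oxidation level. Ring A is fully substituted: methoxy groups stand at C5, C6, C7 and C8, so O1 and the four ether oxygens form an unbroken row of five oxygen-bearing carbons and no aromatic hydrogen remains on this ring. The C3 hydroxyl is the only free OH and has to be distinguished from five methyl ethers. As part of a 3-hydroxy-4-pyranone it chelates metals and is open to oxidative degradation by base and air, while the C5 methoxy group peri to the C4 carbonyl is the ether most easily lost to strong Lewis acids. Electron-rich precursors of ring A oxidise readily to quinones, and the classical oxidative closure of a 2'-hydroxychalcone tends to give aurones when the carbon that becomes C5 is substituted. The real task is therefore to join a complete, hexasubstituted ring A to a C2–C3 unit that already carries ring B and a masked oxygen, in the correct sense. The key step uses two facts: C4 can sit on ring A as a formyl group ortho to the phenolic O1, and C2–C3 is an alkyne bearing ring B on one carbon and a silyloxy group on the other. Ring C then closes by forming C4–C3 and O1–C2 with no later change of oxidation level.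

## Logic of the disconnections

13 to 12. Only the C3 oxygen changes: its O–H bond is exchanged for an O–Si bond. The free 3-hydroxy-4-pyranone is the fragile, metal-binding part of the molecule, so it is carried in masked form through ring construction. The last step then becomes a simple deprotection. The forward step must leave five methyl ethers and the pyranone untouched, which a buffered fluoride source allows.

12 to 6 and 11. The C4–C3 and O1–C2 bonds of ring C are cut. Both bonds end on the two alkyne carbons, so the molecule falls into a ring A piece and a ring B piece of similar size, and the route becomes convergent. All substituents of ring A are already in 6, which has no aryl C–H bond left, and 11 delivers the C3 oxygen already protected. The forward step must cleave the formyl C–H bond, insert the alkyne with the oxygen-bearing carbon toward C4, and keep the acid-labile 11 intact. A silver-free cationic rhodium source, an aprotic solvent and slow addition of 11 are therefore planned.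

11 to 7 and 8 (through 10). First the O–Si bond is cut. Then the bond between the two alkyne carbons is cut with return of the aryl group to the oxygen-bearing carbon, which reveals the ester carbonyl of 7 and a one-carbon carbenoid. The gain is a one-flask access from a cheap benzoate. The forward step needs silylation of the ambident anion 10 on oxygen and not on carbon, which the bulk of 8 is chosen to enforce.

6 to 4. The C4–C4a bond (formyl carbon to ring A) is cut. Compound 4 has a single free ring position and it lies ortho to the hydroxyl, so the regiochemistry is unambiguous. The forward step must formylate a very electron-rich phenol without strong Lewis acids that could cleave methyl ethers. A magnesium phenoxide with a C1 electrophile meets this.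

4 to 1. The C8a–O1 bond (aryl carbon to oxygen) is cut. The two ring hydrogens of 1 are equivalent by symmetry and each lies ortho to a methoxy group, so only one metalation product is possible. The forward step needs complete deprotonation and a mild oxidation of the carbon–boron bond that does not over-oxidise the phenol.

## Other disconnections considered

Alternative 1: This plan cuts the C4a–C8a bond of ring A and goes back to the open-chain triketo ester A1 (methyl 8-(benzyloxy)-2,4-dimethoxy-3,5,7-trioxooctanoate).
- Forward key step: Mg(OMe)2 in methanol would form the chelated polyenolate of A1. The methylene between the C5 and C7 ketones (chain numbering) would acylate the C1 ester carbonyl in a Dieckmann-type Claisen condensation. Enolisation would give the acylphloroglucinol A2 (2-(benzyloxy)-1-(2,4,6-trihydroxy-3,5-dimethoxyphenyl)ethan-1-one).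
- In favour: the chemistry is ionic and metal-catalyst-free, and the reaction type is well understood. A2 is symmetric, so either ortho hydroxyl can later become O1. The C3 oxygen arrives as a robust benzyl ether. On predictability of the reaction class this plan is the better one, since the chosen key step is a proposed extension.
- Against: A1 is a polyenolised chain with two α-methoxy ketone units that must itself be assembled over several steps. It offers competing closures, namely aldol condensation to a resorcinol and O-acylation to a pyranone. From A2 onward, ring C still has to be built by 4-methoxybenzoylation and cyclodehydration, the C5 and C7 hydroxyls methylated, and the benzyl group removed.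
- Comparison: this plan constructs ring A from scratch and differentiates its oxygens, although all four end up as identical methyl ethers and 1 supplies the ring intact. The step count would be roughly double that of the chosen plan.

Alternative 2: This plan cuts C3–C4 and goes back to the dialdehyde A3 (racemic 3,4,5,6-tetramethoxy-2-[1-(4-methoxyphenyl)-2-oxoethoxy]benzaldehyde), which would come from 6 by O-alkylation and redox adjustment.
- Forward key step: the carbene from 3-ethyl-5-(2-hydroxyethyl)-4-methylthiazolium bromide and Et3N would turn the aromatic aldehyde into an acyl anion equivalent. This would add to the aliphatic aldehyde in an intramolecular crossed benzoin reaction and give the dihydroflavonol A4 (racemic trans-3-hydroxy-5,6,7,8-tetramethoxy-2-(4-methoxyphenyl)chroman-4-one). Dehydrogenation would then give 13.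
- In favour: the step is organocatalytic and mild. The C3 oxygen appears directly as the free hydroxyl, so no protecting group is needed there, which is better than the chosen plan on that point. The plan shares compound 6 with the chosen route, an equal starting position. Oxidation of dihydroflavonols to flavonols is reliable.
- Against: two stereocentres (C2 and C3) are created only to be erased. The sense of the benzoin depends on which aldehyde forms the Breslow intermediate, and the aromatic aldehyde is flanked by two ortho substituents. The α-aryloxy aldehyde can expel its aryloxide from the Breslow intermediate and end in a redox esterification. Making A3 requires reducing an ester to an aldehyde beside an aryl aldehyde.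
- Comparison: mechanistically both plans rest on a step that is not established for the exact substrate class, so they are equals in risk. The chosen plan reaches the correct oxidation level directly and is about three steps shorter.

Alternative 3: This plan cuts the C8–C8a bond and, one stage earlier, the C4a–C5 bond, building ring A from dimethyl squarate A5 (3,4-dimethoxycyclobut-3-ene-1,2-dione).
- Precursor: the pyranone A6 (3-(benzyloxy)-5-bromo-2-(4-methoxyphenyl)-4H-pyran-4-one) would be metallated at C5 and added to A5. This would give A7 (racemic 4-[5-(benzyloxy)-6-(4-methoxyphenyl)-4-oxo-4H-pyran-3-yl]-4-hydroxy-2,3-dimethoxycyclobut-2-en-1-one).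
- Forward key step: heating A7 in xylene would open the four-membered ring by 4π electrocyclisation to a dienylketene. A 6π closure onto the unsubstituted pyranone carbon (the later C8a) and tautomerisation would give the hydroquinone A8 (3-(benzyloxy)-5,8-dihydroxy-6,7-dimethoxy-2-(4-methoxyphenyl)-4H-chromen-4-one). Double O-methylation and hydrogenolysis over Pd/C would complete the target.
- In favour: the thermal ring expansion (Moore type) is an established, reagent-free reaction for aryl and heteroaryl carbinols and has complete regiocontrol. On reliability of the key reaction class it is better than the chosen plan. Like the chosen plan, it carries the C3 oxygen protected to the end, an equal point.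
- Against: A6 must first be built with rings B and C in place. Metallated 4-pyranones are prone to ring opening. A8 is an air-sensitive hydroquinone whose chelated C5 hydroxyl methylates sluggishly.
- Comparison: ring A is again made from scratch although it is available intact. The route would need about eight to nine steps against five.

Key step: step 4

Remark on the chemistry: each step is taken to end with a mildly acidic aqueous work-up, so phenoxides, alkoxides and borates are counted in their neutral forms. Compounds 6, 11 and 12 were mapped atom by atom onto 13 and needed no structural correction, so the changes made concern the reagents of step 4 and the one-flask access to 4.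

## Route

Step 1
Reactants: 1 1,2,3,4-tetramethoxybenzene
Product: 4 2,3,4,5-tetramethoxyphenol, via aryllithium 2 (not isolated), via lithium aryltrimethoxyborate 3 (not isolated)
Conditions: n-BuLi, TMEDA, THF, 0 °C; B(OMe)3, −78 °C → rt; 30% H2O2, AcOH, 0 °C → rt
Reagents that add atoms: hydrogen peroxide, OO
Why: Directed ortho-metalation next to a methoxy group; the two ring hydrogens of 1 are symmetry-equivalent, so only one aryllithium can form. Borylation and ipso-oxidation of the aryl–boron bond (1,2-aryl shift from boron to oxygen) place the hydroxyl exactly where lithium stood.

Step 2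
Reactants: 4 2,3,4,5-tetramethoxyphenol
Product: 6 2-hydroxy-3,4,5,6-tetramethoxybenzaldehyde, via salicyl alcohol 5 (not isolated)
Conditions: (CH2O)n, MgCl2, Et3N, MeCN, reflux; 1 M HCl
Reagents that add atoms: formaldehyde (as paraformaldehyde), C=O
Why: Casnati–Skattebøl ortho-formylation: the magnesium phenoxide delivers formaldehyde to the only free ring position, and the resulting magnesium salicyl alkoxide is oxidised to the aldehyde by hydride transfer to a second formaldehyde (Oppenauer type). No strong Lewis acid is present, so the methyl ethers should survive.

Step 3
Reactants: 7 methyl 4-methoxybenzoate; 8 chlorotri(propan-2-yl)silane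
Product: 11 {[(4-methoxyphenyl)ethynyl]oxy}tri(propan-2-yl)silane, via lithium dibromoenolate 9 (not isolated), via lithium ynolate 10 (not isolated)
Conditions: CH2Br2, lithium 2,2,6,6-tetramethylpiperidide (from 2,2,6,6-tetramethylpiperidine and n-BuLi), THF, −78 °C; n-BuLi, −78 °C → rt; 8, −78 °C → rt
Reagents that add atoms: dibromomethane, BrCBr; chlorotri(propan-2-yl)silane 8, CC(C)[Si](Cl)(C(C)C)C(C)C
Why: Kowalski ester homologation: LiCHBr2 adds to the ester and the dibromo ketone is deprotonated to 9; bromine–lithium exchange then triggers a 1,2-aryl shift with loss of LiBr to give ynolate 10. The bulky silyl chloride is expected to silylate this ambident anion on oxygen rather than carbon.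

Step 4
Reactants: 6 2-hydroxy-3,4,5,6-tetramethoxybenzaldehyde; 11 {[(4-methoxyphenyl)ethynyl]oxy}tri(propan-2-yl)silane
Product: 12 5,6,7,8-tetramethoxy-2-(4-methoxyphenyl)-3-{[tri(propan-2-yl)silyl]oxy}-4H-chromen-4-one
Conditions: [Cp*Rh(MeCN)3](SbF6)2 (5 mol %), Cu(OAc)2 (2.2 equiv), 4 Å molecular sieves, ClCH2CH2Cl, 60 °C, slow addition of 11 (1.5 equiv)
Reagents that add atoms: none
Why: Proposed new method: the cationic Cp*Rh fragment (trivalent rhodium) binds the phenoxide of 6 and cleaves the formyl C–H bond by acetate-assisted metalation, giving a five-membered acyl rhodacycle. Alkyne 11 then inserts into the rhodium–acyl bond, the acyl carbon (C4) bonding to the oxygen-bearing alkyne carbon (C3) and rhodium to the aryl-bearing carbon (C2), which gives a seven-membered oxarhodacycle. C–O reductive elimination joins O1 to C2 and closes ring C as the pyranone (a formal [4+2] oxidative annulation closed by C(sp2)–O reductive elimination at rhodium), and the monovalent rhodium released is returned to trivalent rhodium by two equivalents of Cu(OAc)2. The closest known reaction type is the rhodium-catalysed oxidative annulation of salicylaldehydes with diaryl and aryl alkyl alkynes to 2,3-disubstituted chromones; a siloxyalkyne has not been shown as the partner. No stereocentre is formed. The step needs regioselective insertion, and the ketene-like polarisation of 11 (electrophilic oxygen-bearing carbon, nucleophilic aryl-bearing carbon) and the usual preference of rhodium for the aryl-substituted carbon point the same way. It also needs the acid-labile siloxyalkyne to outlast the catalyst: the bulky iPr3Si group, a silver-free rhodium source (monovalent silver is a π-acid toward siloxyalkynes), an aprotic solvent, molecular sieves and slow addition of 11 are chosen for that, and ring A of 6 has no aryl C–H bond to compete with the formyl C–H.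

Step 5
Reactants: 12 5,6,7,8-tetramethoxy-2-(4-methoxyphenyl)-3-{[tri(propan-2-yl)silyl]oxy}-4H-chromen-4-one
Product: 13 3-hydroxy-5,6,7,8-tetramethoxy-2-(4-methoxyphenyl)-4H-chromen-4-one (target)
Conditions: Bu4NF, AcOH, THF, 0 °C
Reagents that add atoms: none
Why: Fluoride-mediated desilylation, driven by the strong Si–F bond, frees the C3 hydroxyl while methyl ethers and the pyranone are inert. The AcOH buffer keeps the flavonol protonated and so guards against base- and air-induced degradation.

## Compound list

1 | 1,2,3,4-tetramethoxybenzene | COc1ccc(OC)c(OC)c1OC | starting material
2 | (2,3,4,5-tetramethoxyphenyl)lithium | [Li]c1cc(OC)c(OC)c(OC)c1OC | intermediate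
3 | lithium trimethoxy(2,3,4,5-tetramethoxyphenyl)borate | [Li+].CO[B-](OC)(OC)c1cc(OC)c(OC)c(OC)c1OC | intermediate
4 | 2,3,4,5-tetramethoxyphenol | COc1cc(O)c(OC)c(OC)c1OC | intermediate
5 | 2-(hydroxymethyl)-3,4,5,6-tetramethoxyphenol (present as its magnesium salt) | COc1c(O)c(CO)c(OC)c(OC)c1OC | intermediate
6 | 2-hydroxy-3,4,5,6-tetramethoxybenzaldehyde | COc1c(O)c(C=O)c(OC)c(OC)c1OC | intermediate
7 | methyl 4-methoxybenzoate | COC(=O)c1ccc(OC)cc1 | starting material
8 | chlorotri(propan-2-yl)silane | CC(C)[Si](Cl)(C(C)C)C(C)C | starting material
9 | lithium 2,2-dibromo-1-(4-methoxyphenyl)ethen-1-olate | [Li+].[O-]C(=C(Br)Br)c1ccc(OC)cc1 | intermediate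
10 | lithium 2-(4-methoxyphenyl)ethyn-1-olate | [Li+].[O-]C#Cc1ccc(OC)cc1 | intermediate
11 | {[(4-methoxyphenyl)ethynyl]oxy}tri(propan-2-yl)silane | COc1ccc(C#CO[Si](C(C)C)(C(C)C)C(C)C)cc1 | intermediate
12 | 5,6,7,8-tetramethoxy-2-(4-methoxyphenyl)-3-{[tri(propan-2-yl)silyl]oxy}-4H-chromen-4-one | COc1ccc(-c2oc3c(OC)c(OC)c(OC)c(OC)c3c(=O)c2O[Si](C(C)C)(C(C)C)C(C)C)cc1 | intermediate
13 | 3-hydroxy-5,6,7,8-tetramethoxy-2-(4-methoxyphenyl)-4H-chromen-4-one | COc1ccc(-c2oc3c(OC)c(OC)c(OC)c(OC)c3c(=O)c2O)cc1 | target

## Step count and risks

Total step count: 5. Longest linear sequence: 4 steps (1 → 4 → 6 → 12 → 13); the branch 7 → 11 adds one step and joins at step 4.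

Step 4 (key step, proposed new method).
- What may go wrong: electrophilic activation of the siloxyalkyne, by protonation with the AcOH co-produced or by π-coordination to the cationic metal, followed by acyl transfer to the phenol of 6 or to traces of water, could outrun formyl C–H activation. Insertion of the alkyne in the reverse sense, or decarbonylation of the acyl rhodacycle before insertion, are the next concerns.
- Fallback (known chemistry), from 6 to 13, bypassing 11 and 12: 6 is treated with an excess of the lithium acetylide made from purchased 1-ethynyl-4-methoxybenzene F1 and n-BuLi. This gives racemic 2-[1-hydroxy-3-(4-methoxyphenyl)prop-2-yn-1-yl]-3,4,5,6-tetramethoxyphenol F2. Oxidation with MnO2 gives 1-(2-hydroxy-3,4,5,6-tetramethoxyphenyl)-3-(4-methoxyphenyl)prop-2-yn-1-one F3. Et2NH in ethanol closes ring C in the 6-endo sense through the enaminone and gives 5,6,7,8-tetramethoxy-2-(4-methoxyphenyl)-4H-chromen-4-one F4. Dimethyldioxirane epoxidises the C2–C3 bond to racemic 3,4,5,6-tetramethoxy-1a-(4-methoxyphenyl)-1a,7a-dihydro-7H-oxireno[2,3-b]chromen-7-one F5, and catalytic TsOH isomerises F5 to 13.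

Step 3.
- What may go wrong: incomplete carbenoid rearrangement, silylation of the ynolate on carbon, or hydrolytic loss of the silyl ynol ether during work-up and purification, since the compound behaves as a masked ketene.
- Fallback, from 8 to 11 through 10: 1-ethynyl-4-methoxybenzene F1 is deprotonated with LiN(SiMe3)2 to lithium (4-methoxyphenyl)acetylide F6. Oxygen transfer from LiOOt-Bu (from t-BuOOH and LiN(SiMe3)2) oxidises F6 to ynolate 10, which is silylated with 8 to give 11.

Step 1.
- What may go wrong: incomplete deprotonation of the ring, or over-oxidation of the very electron-rich phenol by excess peroxide toward quinones.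
- Fallback, from 1 to 4: Vilsmeier–Haack formylation (POCl3, DMF) gives 2,3,4,5-tetramethoxybenzaldehyde F7. Baeyer–Villiger (Dakin-type) oxidation with mCPBA gives 2,3,4,5-tetramethoxyphenyl formate F8, and methanolysis with K2CO3 in MeOH gives 4.

Step 2.
- What may go wrong: slow delivery of formaldehyde because the magnesium phenoxide is chelated by the neighbouring methoxy group, and diversion of the salicyl alcohol stage into diarylmethane formation or O-methoxymethylation on long heating.
- Fallback, from 4 to 6: bromination with NBS at the only free ring position gives 2-bromo-3,4,5,6-tetramethoxyphenol F9. O-deprotonation and bromine–lithium exchange with n-BuLi, then quenching of the aryllithium with DMF, gives 6 after acidic work-up.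

## Further compounds

F1 | step 4 | 1-ethynyl-4-methoxybenzene (purchased) | C#Cc1ccc(OC)cc1
F2 | step 4 | racemic 2-[1-hydroxy-3-(4-methoxyphenyl)prop-2-yn-1-yl]-3,4,5,6-tetramethoxyphenol | COc1ccc(cc1)C#CC(O)c1c(O)c(OC)c(OC)c(OC)c1OC
F3 | step 4 | 1-(2-hydroxy-3,4,5,6-tetramethoxyphenyl)-3-(4-methoxyphenyl)prop-2-yn-1-one | COc1ccc(cc1)C#CC(=O)c1c(O)c(OC)c(OC)c(OC)c1OC
F4 | step 4 | 5,6,7,8-tetramethoxy-2-(4-methoxyphenyl)-4H-chromen-4-one | COc1ccc(-c2cc(=O)c3c(OC)c(OC)c(OC)c(OC)c3o2)cc1
F5 | step 4 | racemic 3,4,5,6-tetramethoxy-1a-(4-methoxyphenyl)-1a,7a-dihydro-7H-oxireno[2,3-b]chromen-7-one (cis-fused epoxide) | COc1ccc(cc1)C12OC1C(=O)c1c(OC)c(OC)c(OC)c(OC)c1O2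
F6 | step 3 | lithium (4-methoxyphenyl)acetylide | [Li]C#Cc1ccc(OC)cc1
F7 | step 1 | 2,3,4,5-tetramethoxybenzaldehyde | COc1cc(C=O)c(OC)c(OC)c1OC
F8 | step 1 | 2,3,4,5-tetramethoxyphenyl formate | COc1cc(OC=O)c(OC)c(OC)c1OC
F9 | step 2 | 2-bromo-3,4,5,6-tetramethoxyphenol | COc1c(O)c(Br)c(OC)c(OC)c1OC
A1 | alternative 1 | methyl 8-(benzyloxy)-2,4-dimethoxy-3,5,7-trioxooctanoate (mixture of stereoisomers and tautomers) | COC(=O)C(OC)C(=O)C(OC)C(=O)CC(=O)COCc1ccccc1
A2 | alternative 1 | 2-(benzyloxy)-1-(2,4,6-trihydroxy-3,5-dimethoxyphenyl)ethan-1-one | COc1c(O)c(OC)c(O)c(C(=O)COCc2ccccc2)c1O
A3 | alternative 2 | racemic 3,4,5,6-tetramethoxy-2-[1-(4-methoxyphenyl)-2-oxoethoxy]benzaldehyde | COc1ccc(cc1)C(C=O)Oc1c(OC)c(OC)c(OC)c(OC)c1C=O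
A4 | alternative 2 | racemic trans-3-hydroxy-5,6,7,8-tetramethoxy-2-(4-methoxyphenyl)chroman-4-one (2R,3R enantiomer drawn) | COc1ccc(cc1)[C@H]1Oc2c(OC)c(OC)c(OC)c(OC)c2C(=O)[C@@H]1O
A5 | alternative 3 | dimethyl squarate (3,4-dimethoxycyclobut-3-ene-1,2-dione) | COC1=C(OC)C(=O)C1=O
A6 | alternative 3 | 3-(benzyloxy)-5-bromo-2-(4-methoxyphenyl)-4H-pyran-4-one | COc1ccc(cc1)-c1occ(Br)c(=O)c1OCc1ccccc1
A7 | alternative 3 | racemic 4-[5-(benzyloxy)-6-(4-methoxyphenyl)-4-oxo-4H-pyran-3-yl]-4-hydroxy-2,3-dimethoxycyclobut-2-en-1-one | COc1ccc(cc1)-c1occ(C2(O)C(=O)C(OC)=C2OC)c(=O)c1OCc1ccccc1
A8 | alternative 3 | 3-(benzyloxy)-5,8-dihydroxy-6,7-dimethoxy-2-(4-methoxyphenyl)-4H-chromen-4-one | COc1ccc(-c2oc3c(O)c(OC)c(OC)c(O)c3c(=O)c2OCc2ccccc2)cc1
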